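You have 150 mM of X in each flask, and the flasks differ in their charge of G.

the same everywhere: X 150 mM

| flask | G | time |
|---|---|---|
| alpha | 15.0 mM |  |
| theta | 30.0 mM |  |
| eta | 97.0 mM | 150 min |

| run | time / min | [J] / mM |
|---|---|---|
| alpha run | 11 | 1.0 |
| alpha run | 35 | 9.2 |
| alpha run | 66 | 30.6 |
| alpha run | 100 | 71.8 |
| alpha run | 150 | 126.0 |
| theta run | 11 | 2.0 |
| theta run | 35 | 16.7 |
| theta run | 66 | 52.1 |
| theta run | 100 | 98.1 |
| theta run | 150 | 137.7 |

(scatter of a reading: 0.4 mM)

- the power of [G] that the first rate follows, about the charge of the alpha run; measure it at two percent of X made into J
- J in the eta run at 150 min, as a share of the X charged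

- Overall: X -> J, with G as catalyst.
- Constant volume, constant temperature.
- What is held in complexes is read along with the free species.
- An order is taken over about fifteen percent of the charge, up and down.

1. Take [X] as the charge less the J read, so that X held in a complex counts as left, and follow the odds O = [J]/[X]. If J turns X into more J (autocatalysis) with rate k[X][J], then ln O rises at a steady rate λ = k times the charge of X, however far the flask has gone.

2. In the theta run O goes from 1.89 at 100 min to 11.2 at 150 min, so λ = 0.0356 /min. In the alpha run O goes from 0.918 to 5.25, so λ = 0.0349 /min, nearly the same although the charge of G differs. Call τ = ln(2)/λ = 19.5 min the doubling time of the odds.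

3. At each of those two times the theta odds are twice the alpha odds, so I read doubling the charge of G as moving the curve forward by one τ.

4. My reckoning for the eta run: its charge of G is 1.69 doublings above that of the theta run, a lead of 33.0 min. The odds at 150 min are then 36.2, which leaves 2.69% of the X and gives J as 97.3% of the charge.

5. The forecast says 98% for the eta run, a little above mine, on the grounds that “J is autocatalytic and G mainly initiates”, and it gives an order of 0.5. The order is taken at a fixed amount of J, not at a fixed time; I have no reckoning of my own for it and take the forecast's.

6. The flask gives 98.0% and an order of 0.55, from these steps: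

    Yx + X ⇌ GX (1.104 /M/min, 0.3714 /min)
    GX → J + Yx (0.05448 /min)
    G → Yx (0.1236 /min)
    X + J → 2 J (0.2184 /M/min)

7. The 2.00% of the charge that is not J in the eta run at 150 min means odds of 48.6, a lead over the theta run of 41.2 min against the 33.0 min I reckoned. In the alpha run J reaches half the charge 20.2 min later than in the theta run, against one doubling time of 19.5 min.

(All runs were computed on assumed constants; scatter was added.)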